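**Retrosynthetic overview**

1. Last bond C11–C13: B-alkyl Suzuki–Miyaura coupling of bromobutenolide 9 (ring A half) with the borylethyl cis-lactone 21. The dimer is heterochiral (5R,10R in the butenolide half, 5′S,10′S in the saturated half), so the two enantiomers of one racemic bromo-elemanolide 8 supply the two halves.
2. 21 comes from the mirror-image bromide 10: debromination, deconjugative opening to the C8′ ketone, equatorial hydride delivery and relactonisation (cis-lactone), α-methylenation, then conjugate addition of a borylmethyl unit with convex-face protonation (C11′).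
3. 8 is made in one flask from the C10 unit 4 (from geranyl acetate) and the C4 lactone 5: C8–C9 by γ-alkylation, C6–C7 by ring-closing Suzuki–Miyaura coupling to a ten-membered (E,E)-germacradienolide, then Cope rearrangement.
4. Enabling feature: on ring A the C10 vinyl and C5 isopropenyl groups form the 1,5-diene C2=C1–C10–C5–C4=C3. This is the Cope retron of a cyclodeca-1(10),4-diene in which C6 and C9 are allylic CH2 groups flanking the butenolide ring, whose C8 is an acidic γ-CH and whose C7 is a β-bromo-enoate carbon (C11–Br stays as the handle for the union).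
5. Ring order: butenolide ring (purchased) → temporary ten-membered carbocycle → ring A by [3,3] shift; in the second half the lactone ring is opened and closed again cis-fused.

Key step: step 4

Remark: locants follow elemane numbering (C1–C15, primed for the saturated-lactone half); the C8 hydrogen of the butenolide half, being γ to the lactone carbonyl, is assumed to equilibrate under base to the epimer with the C8–O bond equatorial (trans to the C10 methyl), which is the configuration of the target.

**Route**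

Step 1
Reactants: 1 geranyl acetate
Product: 2 (2E,6E)-8-hydroxy-3,7-dimethylocta-2,6-dien-1-yl acetate
Conditions: SeO2 (0.3 equiv), t-BuOOH (2 equiv), CH2Cl2, 0 °C to rt, stopped before over-oxidation
Reagents that add atoms: tert-butyl hydroperoxide, CC(C)(C)OO
Why: Riley allylic oxidation (ene reaction of SeO2, then [2,3] shift) should hydroxylate the E methyl group of the electron-richer distal trisubstituted alkene, with the alkene geometry kept and the acetate-bearing alkene left alone.

Step 2
Reactants: 2 (2E,6E)-8-hydroxy-3,7-dimethylocta-2,6-dien-1-yl acetate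
Product: 3 (2E,6E)-2,6-dimethyl-8-(4,4,5,5-tetramethyl-1,3,2-dioxaborolan-2-yl)octa-2,6-dien-1-ol
Conditions: Pd2(dba)3 (2.5 mol %), B2pin2 (1.1 equiv), DMSO, 50 °C
Reagents that add atoms: bis(pinacolato)diboron, CC1(C)OB(OC1(C)C)B1OC(C)(C)C(C)(C)O1
Why: Miyaura-type borylation of an allylic acetate: zerovalent palladium ionises the acetate, the π-allyl complex transmetalates with the diboron and reductive elimination at the primary terminus should give the linear E allylboronate, while the free allylic alcohol is not ionised under these base-free conditions.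

Step 3
Reactants: 3 (2E,6E)-2,6-dimethyl-8-(4,4,5,5-tetramethyl-1,3,2-dioxaborolan-2-yl)octa-2,6-dien-1-ol
Product: 4 2-[(2E,6E)-8-bromo-3,7-dimethylocta-2,6-dien-1-yl]-4,4,5,5-tetramethyl-1,3,2-dioxaborolane
Conditions: CBr4 (1.2 equiv), PPh3 (1.2 equiv), 2,6-lutidine, CH2Cl2, −30 to 0 °C
Reagents that add atoms: carbon tetrabromide, BrC(Br)(Br)Br
Why: Appel reaction: SN2 displacement of the alkoxyphosphonium ion by bromide at the primary allylic carbon should proceed without allylic transposition and under conditions neutral enough for the allylboronate.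

Step 4
Reactants: 4 2-[(2E,6E)-8-bromo-3,7-dimethylocta-2,6-dien-1-yl]-4,4,5,5-tetramethyl-1,3,2-dioxaborolane; 5 3,4-dibromofuran-2(5H)-one
Product: 8 rac-(5R,6R,7aR)-3-bromo-6-ethenyl-6-methyl-5-(prop-1-en-2-yl)-5,6,7,7a-tetrahydro-1-benzofuran-2(4H)-one, via alkylated dibromofuranone 6 (not isolated), via germacradienolide 7 (not isolated)
Conditions: 5 (1.3 equiv), Cs2CO3 (1.3 equiv), DMF, −20 to 0 °C; then dilution to 2 mM with 1,4-dioxane, PdCl2(IPent)(3-chloropyridine) (10 mol %; IPent = 1,3-bis[2,6-di(pentan-3-yl)phenyl]imidazol-2-ylidene), CsF (3 equiv), 60 °C; then 100 °C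
Reagents that add atoms: none
Why: Proposed new method: Cs2CO3 turns the acidic γ-CH2 (C8) of 5 into the 2-oxidofuran, which is alkylated at C8 by the primary allylic bromide of 4 (SN2, C8–C9), and then zerovalent palladium inserts into the β-C–Br bond (C7) of the resulting 3,4-dibromobutenolide 6, the fluoride-activated allylboronate transmetalates and reductive elimination at its α-carbon joins C6 to C7. The closest known reactions are γ-functionalisation of 3,4-dihalofuranone anions, C4-selective Suzuki–Miyaura coupling of 3,4-dibromofuran-2(5H)-one, α-selective coupling of prenyl-type boronates under bulky N-heterocyclic-carbene palladium catalysis, ten-membered ring closures of (E,E)-farnesyl-type chains in germacrane synthesis and the germacrene-to-elemene Cope rearrangement; what is new is their union in one flask and the macrocyclic allyl–alkenyl coupling. Ring closures: the ten-membered carbocycle of 7 closes by intramolecular cross-coupling (macrocyclisation at 2 mM), and ring A then forms from it at 100 °C by a [3,3] sigmatropic (Cope) shift through a chair transition state that makes C5–C10 and breaks C2–C3, driven by the strain of the (E,E)-cyclodecadiene. Stereocentres: C5 and C10 are set together by the E geometry of both trisubstituted alkenes (inherited from geranyl acetate) and the chair transition state, which places vinyl and isopropenyl trans and the C10 methyl cis to isopropenyl, while C8 stays epimerisable through the furanolate under the residual base and should settle with its C–O bond equatorial, trans to the axial C10 methyl, so that C8 epimers and ring conformers of 7 are funnelled into one racemic diastereomer. Selectivity needed: coupling at the α- and not the γ-carbon of the allylboron unit (bulky carbene ligand; the γ-carbon is fully substituted), insertion at C7–Br before C11–Br (β-bromide of a β-bromoenoate), alkylation at C8 and not at the bromine-bearing α-carbon, and ring closure before oligomerisation (high dilution).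

Step 5
Reactants: 8 rac-(5R,6R,7aR)-3-bromo-6-ethenyl-6-methyl-5-(prop-1-en-2-yl)-5,6,7,7a-tetrahydro-1-benzofuran-2(4H)-one
Product: 9 (5R,6R,7aR)-3-bromo-6-ethenyl-6-methyl-5-(prop-1-en-2-yl)-5,6,7,7a-tetrahydro-1-benzofuran-2(4H)-one and 10 (5S,6S,7aS)-3-bromo-6-ethenyl-6-methyl-5-(prop-1-en-2-yl)-5,6,7,7a-tetrahydro-1-benzofuran-2(4H)-one
Conditions: preparative supercritical-fluid chromatography, amylose tris(3,5-dimethylphenylcarbamate) stationary phase, CO2/i-PrOH
Reagents that add atoms: none
Why: Chromatographic resolution on a chiral stationary phase (no bond is changed) separates the enantiomers, both of which are used (9 for the butenolide half, 10 for the saturated half), and the absolute configuration would be assigned by anomalous X-ray dispersion of the bromine atom.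

Step 6
Reactants: 10 (5S,6S,7aS)-3-bromo-6-ethenyl-6-methyl-5-(prop-1-en-2-yl)-5,6,7,7a-tetrahydro-1-benzofuran-2(4H)-one
Product: 11 (5S,6S,7aS)-6-ethenyl-6-methyl-5-(prop-1-en-2-yl)-5,6,7,7a-tetrahydro-1-benzofuran-2(4H)-one
Conditions: Pd(PPh3)4 (5 mol %), Bu3SnH (1.2 equiv), THF, rt
Reagents that add atoms: none
Why: Palladium-catalysed hydrodebromination (oxidative addition of zerovalent palladium into the alkenyl C–Br bond, tin-to-palladium hydride transfer, C–H reductive elimination) should remove the bromine without touching the isolated alkenes or any stereocentre.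

Step 7
Reactants: 11 (5S,6S,7aS)-6-ethenyl-6-methyl-5-(prop-1-en-2-yl)-5,6,7,7a-tetrahydro-1-benzofuran-2(4H)-one
Product: 13 methyl 2-[(1R,4S,5S)-4-ethenyl-4-methyl-2-oxo-5-(prop-1-en-2-yl)cyclohexyl]acetate, via enol lactone 12 (not isolated)
Conditions: KN(SiMe3)2 (1.1 equiv), THF, −78 °C; AcOH (1.2 equiv), −78 °C; then MeOH, TsOH·H2O (0.1 equiv), rt
Reagents that add atoms: methanol, CO
Why: Deconjugative kinetic protonation of the aromatic 2-oxidofuran (dienolate) at its α-carbon C11 gives the enol lactone, whose acid-catalysed methanolysis (the angelica lactone-to-levulinate type of enol-ester alcoholysis) should release the C8 ketone and the C7 acetic ester, with C7 equilibrating through the enol to the equatorial 7R epimer (cis to the C5 isopropenyl group).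

Step 8
Reactants: 13 methyl 2-[(1R,4S,5S)-4-ethenyl-4-methyl-2-oxo-5-(prop-1-en-2-yl)cyclohexyl]acetate
Product: 15 (3aR,5S,6S,7aR)-6-ethenyl-6-methyl-5-(prop-1-en-2-yl)hexahydro-1-benzofuran-2(3H)-one, via hydroxy ester 14 (not isolated)
Conditions: LiBH(s-Bu)3 (1.2 equiv), THF, −78 °C to rt; aq. HCl
Reagents that add atoms: none
Why: Reduction of a cyclohexanone with a bulky borohydride: hydride should arrive from the equatorial direction (the axial path is blocked by the axial C10 methyl), giving the axial 8R alkoxide cis to the equatorial C7 side chain, which closes the cis-fused γ-lactone by intramolecular transesterification.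

Step 9
Reactants: 15 (3aR,5S,6S,7aR)-6-ethenyl-6-methyl-5-(prop-1-en-2-yl)hexahydro-1-benzofuran-2(3H)-one; 16 N,N-dimethylmethylideneammonium iodide
Product: 17 (3S,3aR,5S,6S,7aR)-3-[(dimethylamino)methyl]-6-ethenyl-6-methyl-5-(prop-1-en-2-yl)hexahydro-1-benzofuran-2(3H)-one
Conditions: LiN(i-Pr)2 (1.1 equiv), THF, −78 °C; then 16, −78 °C to rt
Reagents that add atoms: none
Why: Mannich reaction of the lactone lithium enolate with the preformed iminium salt should give the α-aminomethyl lactone (attack from the convex face; this centre is removed in the next step).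

Step 10
Reactants: 17 (3S,3aR,5S,6S,7aR)-3-[(dimethylamino)methyl]-6-ethenyl-6-methyl-5-(prop-1-en-2-yl)hexahydro-1-benzofuran-2(3H)-one
Product: 19 (3aR,5S,6S,7aR)-6-ethenyl-6-methyl-3-methylidene-5-(prop-1-en-2-yl)hexahydro-1-benzofuran-2(3H)-one, via ammonium iodide 18 (not isolated)
Conditions: MeI (5 equiv), MeOH, rt; then NaHCO3 (aq), EtOAc, rt
Reagents that add atoms: none
Why: N-methylation followed by Hofmann-type (E1cB) elimination of trimethylamine from the β-ammonio lactone should give the exocyclic α-methylene lactone without touching C7 or C8.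

Step 11
Reactants: 19 (3aR,5S,6S,7aR)-6-ethenyl-6-methyl-3-methylidene-5-(prop-1-en-2-yl)hexahydro-1-benzofuran-2(3H)-one; 20 2,2′-methylenebis(4,4,5,5-tetramethyl-1,3,2-dioxaborolane)
Product: 21 (3S,3aR,5S,6S,7aR)-6-ethenyl-6-methyl-5-(prop-1-en-2-yl)-3-[2-(4,4,5,5-tetramethyl-1,3,2-dioxaborolan-2-yl)ethyl]hexahydro-1-benzofuran-2(3H)-one
Conditions: CuCl (10 mol %), 4,5-bis(diphenylphosphino)-9,9-dimethylxanthene (10 mol %), LiOt-Bu (1.5 equiv), THF, 0 °C; AcOH, −78 °C
Reagents that add atoms: none
Why: Copper-catalysed conjugate addition of a borylmethylcopper species, formed from the geminal diboron compound by alkoxide-induced deborylative transmetalation to monovalent copper, to the α-methylene lactone; low-temperature protonation of the enolate from the convex face (cis to H-7′ and H-8′) should place the new chain on the concave face, which is the 11′S configuration.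

Step 12
Reactants: 9 (5R,6R,7aR)-3-bromo-6-ethenyl-6-methyl-5-(prop-1-en-2-yl)-5,6,7,7a-tetrahydro-1-benzofuran-2(4H)-one; 21 (3S,3aR,5S,6S,7aR)-6-ethenyl-6-methyl-5-(prop-1-en-2-yl)-3-[2-(4,4,5,5-tetramethyl-1,3,2-dioxaborolan-2-yl)ethyl]hexahydro-1-benzofuran-2(3H)-one
Product: 22 CNP0332736.1, the target
Conditions: PdCl2(dppf) (10 mol %), Ag2O (1.5 equiv), K2CO3 (2 equiv), THF, 60 °C
Reagents that add atoms: none
Why: B-alkyl Suzuki–Miyaura coupling: oxidative addition of zerovalent palladium into the α-C–Br bond of the butenolide, silver-oxide-assisted transmetalation of the primary alkylboronate and reductive elimination should form C11–C13 under water-free conditions that spare both lactones and all stereocentres.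

**Compound list**

1 | geranyl acetate, (2E)-3,7-dimethylocta-2,6-dien-1-yl acetate | CC(C)=CCC/C(C)=C/COC(C)=O | starting material
2 | (2E,6E)-8-hydroxy-3,7-dimethylocta-2,6-dien-1-yl acetate | OC/C(C)=C/CC/C(C)=C/COC(C)=O | intermediate
3 | (2E,6E)-2,6-dimethyl-8-(4,4,5,5-tetramethyl-1,3,2-dioxaborolan-2-yl)octa-2,6-dien-1-ol | OC/C(C)=C/CC/C(C)=C/CB1OC(C)(C)C(C)(C)O1 | intermediate
4 | 2-[(2E,6E)-8-bromo-3,7-dimethylocta-2,6-dien-1-yl]-4,4,5,5-tetramethyl-1,3,2-dioxaborolane | BrC/C(C)=C/CC/C(C)=C/CB1OC(C)(C)C(C)(C)O1 | intermediate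
5 | 3,4-dibromofuran-2(5H)-one | O=C1OCC(Br)=C1Br | starting material
6 | 3,4-dibromo-5-[(2E,6E)-2,6-dimethyl-8-(4,4,5,5-tetramethyl-1,3,2-dioxaborolan-2-yl)octa-2,6-dien-1-yl]furan-2(5H)-one (racemic) | O=C1OC(C/C(C)=C/CC/C(C)=C/CB2OC(C)(C)C(C)(C)O2)C(Br)=C1Br | intermediate
7 | (5E,9E)-3-bromo-6,10-dimethyl-4,7,8,11-tetrahydrocyclodeca[b]furan-2(11aH)-one (racemic; 11-bromo-13-nor-germacra-1(10),4,7(11)-trien-12,8-olide) | O=C1OC2C/C(C)=C/CC/C(C)=C/CC2=C1Br | intermediate
8 | rac-(5R,6R,7aR)-3-bromo-6-ethenyl-6-methyl-5-(prop-1-en-2-yl)-5,6,7,7a-tetrahydro-1-benzofuran-2(4H)-one (racemate, one enantiomer drawn; elemane descriptors 5R*,8R*,10R*) | C=C[C@@]1(C)C[C@H]2OC(=O)C(Br)=C2C[C@@H]1C(=C)C | intermediate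
9 | (5R,6R,7aR)-3-bromo-6-ethenyl-6-methyl-5-(prop-1-en-2-yl)-5,6,7,7a-tetrahydro-1-benzofuran-2(4H)-one (elemane 5R,8R,10R) | C=C[C@@]1(C)C[C@H]2OC(=O)C(Br)=C2C[C@@H]1C(=C)C | intermediate
10 | (5S,6S,7aS)-3-bromo-6-ethenyl-6-methyl-5-(prop-1-en-2-yl)-5,6,7,7a-tetrahydro-1-benzofuran-2(4H)-one (elemane 5S,8S,10S) | C=C[C@]1(C)C[C@@H]2OC(=O)C(Br)=C2C[C@H]1C(=C)C | intermediate
11 | (5S,6S,7aS)-6-ethenyl-6-methyl-5-(prop-1-en-2-yl)-5,6,7,7a-tetrahydro-1-benzofuran-2(4H)-one | C=C[C@]1(C)C[C@@H]2OC(=O)C=C2C[C@H]1C(=C)C | intermediate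
12 | (5S,6S)-6-ethenyl-6-methyl-5-(prop-1-en-2-yl)-4,5,6,7-tetrahydro-1-benzofuran-2(3H)-one (enol lactone) | C=C[C@]1(C)CC2=C(CC(=O)O2)C[C@H]1C(=C)C | intermediate
13 | methyl 2-[(1R,4S,5S)-4-ethenyl-4-methyl-2-oxo-5-(prop-1-en-2-yl)cyclohexyl]acetate | O=C1C[C@@](C)(C=C)[C@H](C(=C)C)C[C@@H]1CC(=O)OC | intermediate
14 | methyl 2-[(1R,2R,4S,5S)-4-ethenyl-2-hydroxy-4-methyl-5-(prop-1-en-2-yl)cyclohexyl]acetate (formed as its lithium alkoxide) | O[C@@H]1C[C@@](C)(C=C)[C@H](C(=C)C)C[C@@H]1CC(=O)OC | intermediate
15 | (3aR,5S,6S,7aR)-6-ethenyl-6-methyl-5-(prop-1-en-2-yl)hexahydro-1-benzofuran-2(3H)-one (cis-fused) | O=C1O[C@@H]2C[C@@](C)(C=C)[C@H](C(=C)C)C[C@@H]2C1 | intermediate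
16 | N,N-dimethylmethylideneammonium iodide | C=[N+](C)C.[I-] | starting material
17 | (3S,3aR,5S,6S,7aR)-3-[(dimethylamino)methyl]-6-ethenyl-6-methyl-5-(prop-1-en-2-yl)hexahydro-1-benzofuran-2(3H)-one (aminomethyl on the convex face) | CN(C)C[C@H]1C(=O)O[C@@H]2C[C@@](C)(C=C)[C@H](C(=C)C)C[C@H]12 | intermediate
18 | {[(3S,3aR,5S,6S,7aR)-6-ethenyl-6-methyl-2-oxo-5-(prop-1-en-2-yl)octahydro-1-benzofuran-3-yl]methyl}trimethylammonium iodide | C[N+](C)(C)C[C@H]1C(=O)O[C@@H]2C[C@@](C)(C=C)[C@H](C(=C)C)C[C@H]12.[I-] | intermediate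
19 | (3aR,5S,6S,7aR)-6-ethenyl-6-methyl-3-methylidene-5-(prop-1-en-2-yl)hexahydro-1-benzofuran-2(3H)-one (elemane 5S,7R,8R,10S) | C=C1C(=O)O[C@@H]2C[C@@](C)(C=C)[C@H](C(=C)C)C[C@H]12 | intermediate
20 | 2,2′-methylenebis(4,4,5,5-tetramethyl-1,3,2-dioxaborolane) | CC1(C)OB(CB2OC(C)(C)C(C)(C)O2)OC1(C)C | starting material
21 | (3S,3aR,5S,6S,7aR)-6-ethenyl-6-methyl-5-(prop-1-en-2-yl)-3-[2-(4,4,5,5-tetramethyl-1,3,2-dioxaborolan-2-yl)ethyl]hexahydro-1-benzofuran-2(3H)-one | CC1(C)OB(CC[C@@H]2C(=O)O[C@@H]3C[C@@](C)(C=C)[C@H](C(=C)C)C[C@H]23)OC1(C)C | intermediate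
22 | CNP0332736.1: (5R,6R,7aR)-6-ethenyl-3-{2-[(3S,3aR,5S,6S,7aR)-6-ethenyl-6-methyl-2-oxo-5-(prop-1-en-2-yl)octahydro-1-benzofuran-3-yl]ethyl}-6-methyl-5-(prop-1-en-2-yl)-5,6,7,7a-tetrahydro-1-benzofuran-2(4H)-one (elemane 5R,8R,10R and 5′S,7′R,8′R,10′S,11′S) | C=C[C@@]1(C)C[C@H]2OC(=O)C(CC[C@@H]3C(=O)O[C@@H]4C[C@@](C)(C=C)[C@H](C(=C)C)C[C@H]34)=C2C[C@@H]1C(=C)C | target

**Step count and risks**

Total step count: 12. Longest linear sequence: 12 steps (steps 1 to 12; bromide 9 from step 5 joins in step 12).

Steps most likely to fail: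

1. Step 4. The allylboron unit may couple through its γ-carbon (eight-membered ring), chains may oligomerise instead of closing the ten-membered ring, and the furanolate may condense with unreacted 5. Fallback with known reactions taken one at a time, setting out from 3 and 5 and returning at 8. C4-selective Suzuki–Miyaura coupling of 5 with allylboronate 3 (PdCl2(IPent)(3-chloropyridine), K3PO4, THF/H2O) should give the hydroxy-geranyl bromobutenolide F1. MsCl, 2,4,6-collidine and LiCl in DMF should give the allylic chloride F2. Slow addition of F2 to LiN(SiMe3)2 in THF (high dilution, −78 to 0 °C) should close the ten-membered ring by intramolecular γ-alkylation of the furanolate, the type of closure used for germacrane rings from (E,E)-farnesyl-type allylic chlorides, to give 7. Heating 7 in toluene at 100 °C rejoins the route at 8.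

2. Step 11. tert-Butoxide may add in place of the borylmethyl group, the borylmethylcopper species may be protonated before it adds, and C11′ may equilibrate under base to the convex-chain epimer. Fallback setting out from 19 and returning at 22, so that step 12 is bypassed as well. CuI-catalysed conjugate addition of (i-PrO)Me2SiCH2MgCl (THF, −78 °C, NH4Cl quench) should give the silylethyl lactone F3. Tamao–Fleming oxidation (KF, KHCO3, H2O2, THF/MeOH) should give the hydroxyethyl lactone F4. I2, PPh3 and imidazole should give the iodoethyl lactone F5. Zinc dust with LiCl in THF should give the alkylzinc iodide F6, which in a Negishi coupling with 9 (PdCl2(dppf), THF, 40 °C) should give 22.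

3. Step 7. The furanolate may be protonated at C8 (returning 11), the enol lactone may reconjugate before methanolysis, and methanol may add to the isopropenyl group under acid. Fallback setting out from 11 and returning at 15. Conjugate reduction with SmI2 (THF/HMPA, t-BuOH) should give the saturated trans-lactone F7. AlMe3 with MeNHOMe·HCl should open it to the hydroxy N-methoxy-N-methylamide F8. Dess–Martin oxidation should give the keto amide F9, in which C7 equilibrates to the equatorial epimer. LiBH(s-Bu)3 followed by TsOH should give 15.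

**Further compounds**

F1 | step 4 | 3-bromo-4-[(2E,6E)-8-hydroxy-3,7-dimethylocta-2,6-dien-1-yl]furan-2(5H)-one | O=C1OCC(C/C=C(C)/CC/C=C(C)/CO)=C1Br
F2 | step 4 | 3-bromo-4-[(2E,6E)-8-chloro-3,7-dimethylocta-2,6-dien-1-yl]furan-2(5H)-one | O=C1OCC(C/C=C(C)/CC/C=C(C)/CCl)=C1Br
F3 | step 11 | (3S,3aR,5S,6S,7aR)-3-{2-[dimethyl(propan-2-yloxy)silyl]ethyl}-6-ethenyl-6-methyl-5-(prop-1-en-2-yl)hexahydro-1-benzofuran-2(3H)-one | CC(C)O[Si](C)(C)CC[C@@H]1C(=O)O[C@@H]2C[C@@](C)(C=C)[C@H](C(=C)C)C[C@H]12
F4 | step 11 | (3S,3aR,5S,6S,7aR)-6-ethenyl-3-(2-hydroxyethyl)-6-methyl-5-(prop-1-en-2-yl)hexahydro-1-benzofuran-2(3H)-one | OCC[C@@H]1C(=O)O[C@@H]2C[C@@](C)(C=C)[C@H](C(=C)C)C[C@H]12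
F5 | step 11 | (3S,3aR,5S,6S,7aR)-6-ethenyl-3-(2-iodoethyl)-6-methyl-5-(prop-1-en-2-yl)hexahydro-1-benzofuran-2(3H)-one | ICC[C@@H]1C(=O)O[C@@H]2C[C@@](C)(C=C)[C@H](C(=C)C)C[C@H]12
F6 | step 11 | {2-[(3S,3aR,5S,6S,7aR)-6-ethenyl-6-methyl-2-oxo-5-(prop-1-en-2-yl)octahydro-1-benzofuran-3-yl]ethyl}zinc iodide | I[Zn]CC[C@@H]1C(=O)O[C@@H]2C[C@@](C)(C=C)[C@H](C(=C)C)C[C@H]12
F7 | step 7 | (3aR,5S,6S,7aS)-6-ethenyl-6-methyl-5-(prop-1-en-2-yl)hexahydro-1-benzofuran-2(3H)-one (trans-fused) | C=C[C@]1(C)C[C@@H]2OC(=O)C[C@H]2C[C@H]1C(=C)C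
F8 | step 7 | 2-[(1R,2S,4S,5S)-4-ethenyl-2-hydroxy-4-methyl-5-(prop-1-en-2-yl)cyclohexyl]-N-methoxy-N-methylacetamide | C=C[C@]1(C)C[C@H](O)[C@@H](CC(=O)N(C)OC)C[C@H]1C(=C)C
F9 | step 7 | 2-[(1R,4S,5S)-4-ethenyl-4-methyl-2-oxo-5-(prop-1-en-2-yl)cyclohexyl]-N-methoxy-N-methylacetamide | C=C[C@]1(C)CC(=O)[C@@H](CC(=O)N(C)OC)C[C@H]1C(=C)C
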